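# Proposed total synthesis of CNP0265287.1 (compound 20)

## Analysis of the target

The target 20 is an enolized bicyclo[3.3.1]nonane-2,4,9-trione. The numbering used for every bicyclic compound below is: C1, the bridgehead with a prenyl group; C2, the carbonyl carbon next to it; C3, the carbon with the isobutyryl group; C4, the enol carbon; C5, the bridgehead with the methyl group; C6, the CH2; C7, the CH with the second prenyl group (its CH2 is C10); C8, the CMe2 carbon; C9, the bridging carbonyl carbon. Ring A is C1–C2–C3–C4–C5–C9 and ring B is C1–C8–C7–C6–C5–C9.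

There are three stereocentres, (1R,5R,7R) in the tautomer drawn. C1 and C5 are tied to each other by the bicycle. The C7 prenyl group is endo, that is on the side of the C2–C3–C4 bridge and cis to the C1–C2 and C5–C4 bonds, so ring B cannot keep a chair with an equatorial C7 substituent. The C1–C8 bond joins a bridgehead quaternary carbon, flanked by two carbonyl groups, to a second fully substituted carbon.

The sensitive groups are the acylated β-triketone (tautomers, acidity, retro-Claisen opening at C9 by hard nucleophiles) and two trisubstituted alkenes, which exclude protic acid, electrophiles and unselective hydrogenation late in the route.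

Three things make the synthesis hard:
- the C1–C8 bond;
- the endo configuration at C7, which chair-like closures of ring B do not give;
- the absolute configuration of a core whose bridgeheads differ only as methyl versus prenyl.

The plan is built on one feature. Without the groups at C1, C3 and C7, ring A with its C5 methyl group has a mirror plane through C5 and C2, so C1/C3 and C9/C4 are enantiotopic pairs. C7 can carry an oxygen atom instead of its prenyl group while ring B is closed.

## Retrosynthetic reasoning

**20 to 19 to 17 (O–CH3 and C3–acyl bonds).** The acylated β-triketone is the most labile part, so it is made last. It comes from its methyl enol ether 19, and the isobutyryl group is put on C3 of the vinylogous ester 17 by vinylic metalation and reaction with an isobutyryl electrophile. Ring A is therefore carried through the route as one defined, non-acidic vinylogous ester with the carbonyl at C2 and the methoxy group at C4.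

**17 to 15 (C10–C11 and C7–H bonds).** The prenyl group at C7 is cut between its CH2 (C10) and its alkene carbon, and the C7–H bond is removed, which gives the 7-methylidene compound 15. The cut is made here because no ring closure gives endo C7 directly, whereas on the finished bicycle the two faces of a trigonal C7 differ strongly: ring A blocks the endo face. The forward reaction must add hydrogen to C7 from the exo face and a 2-methylpropenyl group to C10; hydroboration followed by sp3–sp2 cross-coupling does both.

**15 to 13 (C1–prenyl bond).** The bridgehead prenyl group is removed. C1–H in 13 lies between the C2 and C9 carbonyl groups, and a bridgehead carbanion is accessible in this ring system. This step also tells the two bridgeheads apart, because C5 already carries its methyl group.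

**13 to 12 to 11 to 10 (functional group changes at C7).** The methylidene group comes from a C7 ketone (12), the ketone from the exo alcohol 11, and 11 from the bridged mixed ketal 10, in which the C7 oxygen is tied to C9. The C7 oxygen is a relay: it is needed for the key step and is then erased.

**10 to 9 (C2=O).** The C2 carbonyl is traced back to a CH2 group. C2 is the only allylic CH2 of the enol ether in 9, because the other allylic position, C5, is quaternary.

**9 to 7 (C1–C8 and O7–C9 bonds, key disconnection).** Cutting C1–C8 and the ketal bond O7–C9 opens ring B and leads to 7, a 6,6-disubstituted 1,5-dimethoxycyclohexa-1,4-diene with a trisubstituted epoxide in the side chain. Its ring is achiral, because the two enol ethers are mirror images of each other; the only stereocentre is the epoxide carbon C7.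
- Why here: C1 is by nature a nucleophilic enol carbon and C8 a tertiary, cation-stabilizing carbon, so this polar bond formation matches the innate reactivity of both ends.
- What is gained: ring B, the hindered C1–C8 bond and the stereocentres C1, C5 and C9, all from one stereocentre.
- What the forward reaction must achieve: selection of one of the two enol ethers by the epoxide, and attack at the tertiary epoxide carbon.

**7 to 5 and 3 (C5–C6 bond).** The side chain is attached by alkylation of the dienyl anion 6, made from 5, with the epoxy bromide 3. This bond is a primary SN2 alkylation and is therefore made first; the hard bond is left to the intramolecular step.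

**5 to 4, and 3 to 2 to 1.** The diene 5 is the Birch product of 4. The bromide 3 comes from the epoxy alcohol 2, which a tartrate-controlled epoxidation makes from 1; this is the only step in which the absolute configuration is set by a reagent.

## Alternatives that were turned down

**Alternative 1: the textbook disconnection (C1–C2 and C4–C5).** Both bonds from the bridgeheads to ring A are cut, which leads to the ring B enol ether A1 and malonyl dichloride A2. The forward key step is an Effenberger-type cyclization to the trione A3, followed by C3 acylation. It was turned down for three reasons: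
- C1, C5 and C7 are the alternating positions of ring B, so their axial bonds point to the same face. The malonyl bridge needs the axial bonds at C1 and C5, and with the C7 prenyl group equatorial the bridge forms on the face of the C7 hydrogen. The product A3 therefore belongs to the exo series, the wrong relative configuration.
- A1 must first be made as a single enantiomer with four ring substituents, which costs more steps than the whole ring B costs in the chosen route.
- The acylation has to take place at a neopentyl enol carbon next to CMe2, in the presence of acid chloride and HCl, which the prenyl groups do not tolerate well.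

**Alternative 2: annulation of the aromatic ring (C5–C6 and C1–C8).** The fully substituted acylphloroglucinol A4 is combined with the enal A5 in an alkylative dearomatization–annulation: SN2'-type Michael addition and loss of acetate, then intramolecular Michael addition to the β,β-dimethyl enal. The product is the formyl bicycle A6. It was turned down for four reasons:
- The two nucleophilic ring carbons of A4 differ only as C–methyl versus C–prenyl. Nothing in the mechanism decides which one attacks the CH2 end first, so the isomer with exchanged bridgeheads is expected as well.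
- The C7 formyl group is epimerizable under the basic conditions and should settle exo.
- The absolute configuration would depend on ion pairing of a catalyst with an unsymmetrical phenoxide.
- Turning CHO into prenyl costs three to four steps without correcting C7.

**Alternative 3: chiral pool (lavandulyl mapping).** C6, C7, C8, the two methyl groups on C8 and the C7 prenyl group are the ten carbons of a lavandulyl group. Alkylation of 6 with (S)-lavandulyl bromide A7 would give the diene A8. Protonation of its isopropenyl group and closure of the tertiary cation onto an enol ether would give the bicycle A9. It was turned down for three reasons: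
- The chair-like closure puts the C7 prenyl group equatorial, which means exo. With the correct C7 configuration, the core of A9 is the mirror image of the one needed.
- The proton would have to choose the isopropenyl group over the prenyl alkene and two acid-labile enol ethers.
- A7 derives from the unnatural enantiomer of lavandulol and is a β-branched, slow electrophile.

The useful lesson is that C7 should not carry its carbon substituent when ring B is closed.

Key step: step 5

## Route

Remark on the chemistry: 20 is an enolized β-triketone that should exist as a mixture of rapidly interconverting enol tautomers; it is drawn and named as the 4-hydroxy-2-oxo tautomer of the task.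

Step 1
Reactants: 1 3-methylbut-2-en-1-ol (prenol)
Product: 2 (S)-(3,3-dimethyloxiran-2-yl)methanol
Conditions: Ti(OiPr)4 (10 mol %), L-(+)-diethyl tartrate (12 mol %), t-BuOOH, 4 Å molecular sieves, CH2Cl2, −20 °C
Reagents that add atoms: tert-butyl hydroperoxide, CC(C)(C)OO
Why: Sharpless asymmetric epoxidation of a 3,3-disubstituted allylic alcohol; the L-(+)-tartrate catalyst delivers oxygen to the face that gives the (S) epoxide, the same sense as for other allylic alcohols with this tartrate. This stereocentre (later C7) is the only one set by a reagent.

Step 2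
Reactants: 2 (S)-(3,3-dimethyloxiran-2-yl)methanol
Product: 3 (R)-3-(bromomethyl)-2,2-dimethyloxirane
Conditions: CBr4, PPh3, 2,6-lutidine, CH2Cl2, 0 °C
Reagents that add atoms: tetrabromomethane, BrC(Br)(Br)Br
Why: Appel reaction at the primary carbinol under buffered conditions; no bond to the stereocentre is touched, and the descriptor changes from S to R only because CH2Br outranks the ring carbon.

Step 3
Reactants: 4 2,6-dimethoxytoluene
Product: 5 1,5-dimethoxy-6-methylcyclohexa-1,4-diene
Conditions: Li, liquid NH3, THF, t-BuOH, −78 to −33 °C
Reagents that add atoms: none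
Why: Birch reduction; the methoxy-bearing carbons stay sp2, so the skipped diene has its methyl-bearing CH between the two enol ethers, which is the ring A pattern with C5 in place.

Step 4
Reactants: 5 1,5-dimethoxy-6-methylcyclohexa-1,4-diene; 3 (R)-3-(bromomethyl)-2,2-dimethyloxirane
Product: 7 6-{[(2S)-3,3-dimethyloxiran-2-yl]methyl}-1,5-dimethoxy-6-methylcyclohexa-1,4-diene, via dienyllithium 6 (not isolated)
Conditions: t-BuLi, THF, −78 °C; then 3, −78 to −40 °C
Reagents that add atoms: none
Why: Deprotonation of the C–H between the two enol ethers gives a pentadienyl anion whose methoxy groups sit on nodal carbons; it should alkylate at its central carbon by SN2 at the primary bromide and so form the C5–C6 bond and the quaternary C5. The epoxide carbons (secondary next to the reacting CH2, and tertiary) are too hindered to compete, and the ring of 7 stays achiral.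

Step 5
Reactants: 7 6-{[(2S)-3,3-dimethyloxiran-2-yl]methyl}-1,5-dimethoxy-6-methylcyclohexa-1,4-diene
Product: 9 (7S)-4,9-dimethoxy-5,8,8-trimethyl-7,9-epoxybicyclo[3.3.1]non-3-ene (bridged mixed ketal), via oxocarbenium triflate 8 (not isolated)
Conditions: Me3SiOTf (0.3 equiv), 2,6-lutidine (0.5 equiv), CH2Cl2, −78 °C
Reagents that add atoms: none
Why: Silylation of the epoxide oxygen lets the tertiary C8–O bond ionize while the enol ether carbon C1 attacks C8 from the back side; the closest known reaction type is the Lewis-acid-promoted epoxide-opening (cation–olefin) cyclization of enol ethers. Ring B closes 6-endo with respect to the epoxide (attack at the distal tertiary carbon, not 5-exo at C7) and 6-(enolendo) with respect to the nucleophile. The oxocarbenium ion 8 is then captured by the C7 silyloxy oxygen in a 5-exo-trig closure, which gives the oxygen-bridged ketal and returns the silyl group. C7 is the only controlling element: in the chair-like transition state the C7–O bond must be anti to the forming C1–C8 bond, so it lies pseudo-equatorial (exo) and only one of the two diastereotopic enol ethers can reach C8; this choice sets C1 and C5 together, and C9 follows because only an exo oxygen can bridge to C9. The step needs group selectivity between the enol ethers (secured by the (S) epoxide and the chair), Markovnikov regioselectivity (tertiary C8 over secondary C7) and C-alkylation in preference to hydride shift of the activated epoxide (favoured by the low temperature and the high π-nucleophilicity of the enol ether). The minor closure would give an endo C7–O compound that cannot form the ketal, so any leakage should appear as a separable diastereomer and not as lower enantiomeric purity after C7 is oxidized.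

Step 6
Reactants: 9 (7S)-4,9-dimethoxy-5,8,8-trimethyl-7,9-epoxybicyclo[3.3.1]non-3-ene
Product: 10 (7S)-4,9-dimethoxy-5,8,8-trimethyl-7,9-epoxybicyclo[3.3.1]non-3-en-2-one
Conditions: t-BuOOH, Pd(OH)2 on carbon (5 mol %), K2CO3, CH2Cl2, 0 °C
Reagents that add atoms: tert-butyl hydroperoxide, CC(C)(C)OO
Why: Radical allylic C–H oxidation with tert-butyl hydroperoxide; C2 is the only allylic CH2 of the enol ether (C5 is quaternary), and the allylic peroxide should collapse under base to the vinylogous ester. The carbonyl thus comes to lie next to C1, as the bridgehead metalation in step 10 requires, while the ketal protects C9 and O7.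

Step 7
Reactants: 10 (7S)-4,9-dimethoxy-5,8,8-trimethyl-7,9-epoxybicyclo[3.3.1]non-3-en-2-one
Product: 11 (7S)-7-hydroxy-4-methoxy-5,8,8-trimethylbicyclo[3.3.1]non-3-ene-2,9-dione (hydroxyl exo)
Conditions: pyridinium p-toluenesulfonate (cat.), acetone–H2O, 40 °C
Reagents that add atoms: water, O
Why: Acid hydrolysis of the strained bridged mixed ketal; opening of the O7–C9 bond relieves the strain of the oxygen-bridged ring, so it should be faster than hydrolysis of the vinylogous ester. C7 keeps its configuration, and the γ-hydroxy ketone has no retro-aldol pathway.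

Step 8
Reactants: 11 (7S)-7-hydroxy-4-methoxy-5,8,8-trimethylbicyclo[3.3.1]non-3-ene-2,9-dione
Product: 12 4-methoxy-5,8,8-trimethylbicyclo[3.3.1]non-3-ene-2,7,9-trione
Conditions: Dess–Martin periodinane, NaHCO3, CH2Cl2, 0 °C to rt
Reagents that add atoms: none
Why: Dess–Martin oxidation of the secondary alcohol under buffered, non-basic conditions; the relay stereocentre C7 is erased after it has set C1 and C5, which are locked by the bicycle and cannot epimerize.

Step 9
Reactants: 12 4-methoxy-5,8,8-trimethylbicyclo[3.3.1]non-3-ene-2,7,9-trione
Product: 13 4-methoxy-5,8,8-trimethyl-7-methylidenebicyclo[3.3.1]non-3-ene-2,9-dione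
Conditions: Ph3PCH3Br, KN(SiMe3)2, THF, 0 °C; then 12, 0 °C to rt
Reagents that add atoms: methyltriphenylphosphonium bromide, C[P+](c1ccccc1)(c1ccccc1)c1ccccc1.[Br-]
Why: Wittig methylenation; the C7 ketone has one quaternary neighbour and should react before the C9 ketone (flanked by quaternary C5 and the branched bridgehead C1, and part of the β-dicarbonyl array) and before the ester-like C2 carbonyl. Deprotonation at C1 by excess ylide is harmless because a bridgehead cannot invert.

Step 10
Reactants: 13 4-methoxy-5,8,8-trimethyl-7-methylidenebicyclo[3.3.1]non-3-ene-2,9-dione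
Product: 15 4-methoxy-5,8,8-trimethyl-7-methylidene-1-(3-methylbut-2-en-1-yl)bicyclo[3.3.1]non-3-ene-2,9-dione, via bridgehead organolithium 14 (not isolated)
Conditions: LiN(iPr)2, THF, −78 °C; then prenyl bromide, −78 to −30 °C
Reagents that add atoms: prenyl bromide (1-bromo-3-methylbut-2-ene), CC(C)=CCBr
Why: Bridgehead metalation and alkylation, a known reaction type for bicyclo[3.3.1]nonane-2,9-diones; C1–H is α' to the vinylogous ester carbonyl and also next to C9, and the bridgehead carbanion is accessible in this ring size. Alkylation can only occur with retention, and it sets the prenyl-bearing quaternary C1 next to C8.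

Step 11
Reactants: 15 4-methoxy-5,8,8-trimethyl-7-methylidene-1-(3-methylbut-2-en-1-yl)bicyclo[3.3.1]non-3-ene-2,9-dione
Product: 17 (7R)-4-methoxy-5,8,8-trimethyl-1,7-bis(3-methylbut-2-en-1-yl)bicyclo[3.3.1]non-3-ene-2,9-dione (C7 group endo), via B-alkyl-9-BBN 16 (not isolated)
Conditions: 9-BBN dimer, THF, 0 °C to rt; then 1-bromo-2-methylprop-1-ene, Pd(dppf)Cl2 (5 mol %), AsPh3, Cs2CO3, DMF–H2O, rt to 45 °C
Reagents that add atoms: 1-bromo-2-methylprop-1-ene, CC(C)=CBr
Why: Hydroboration followed by B-alkyl Suzuki–Miyaura coupling; the borane should add to the 1,1-disubstituted alkene from the exo face because ring A closes the endo face, so hydrogen goes to C7 exo and C10 ends up endo, which sets (7R). The coupling with the vinyl bromide then completes the prenyl group; the trisubstituted prenyl alkene and the hindered carbonyl groups should be much slower toward 9-BBN.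

Step 12
Reactants: 17 (7R)-4-methoxy-5,8,8-trimethyl-1,7-bis(3-methylbut-2-en-1-yl)bicyclo[3.3.1]non-3-ene-2,9-dione
Product: 19 (7R)-4-methoxy-5,8,8-trimethyl-1,7-bis(3-methylbut-2-en-1-yl)-3-(2-methylpropanoyl)bicyclo[3.3.1]non-3-ene-2,9-dione, via C3 vinyllithium 18 (not isolated)
Conditions: lithium 2,2,6,6-tetramethylpiperidide (from the amine and n-BuLi), THF, −78 °C; then isobutyryl chloride, −78 °C
Reagents that add atoms: isobutyryl chloride (2-methylpropanoyl chloride), CC(C)C(Cl)=O
Why: Directed vinylic lithiation at C3, between the carbonyl and the methoxy-bearing carbon of the vinylogous ester, and C-acylation with an acid chloride; a known reaction type for 3-alkoxyenones of this ring system. No other acidic C–H remains, and the hindered amide does not add to C9.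

Step 13
Reactants: 19 (7R)-4-methoxy-5,8,8-trimethyl-1,7-bis(3-methylbut-2-en-1-yl)-3-(2-methylpropanoyl)bicyclo[3.3.1]non-3-ene-2,9-dione
Product: 20 (1R,5R,7R)-4-hydroxy-5,8,8-trimethyl-1,7-bis(3-methylbut-2-en-1-yl)-3-(2-methylpropanoyl)bicyclo[3.3.1]non-3-ene-2,9-dione (target)
Conditions: LiCl, DMSO, 120 °C; then dilute aq. HCl
Reagents that add atoms: none
Why: SN2 demethylation of the vinylogous ester by chloride at the methyl carbon (Krapcho-type); chloride does not attack C9, so retro-Claisen opening is avoided, and protonation should give the enolized triketone 20.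

## Compound list

1 | 3-methylbut-2-en-1-ol (prenol) | CC(C)=CCO | starting material
2 | (S)-(3,3-dimethyloxiran-2-yl)methanol | CC1(C)O[C@H]1CO | intermediate
3 | (R)-3-(bromomethyl)-2,2-dimethyloxirane | CC1(C)O[C@H]1CBr | intermediate
4 | 2,6-dimethoxytoluene | COc1cccc(OC)c1C | starting material
5 | 1,5-dimethoxy-6-methylcyclohexa-1,4-diene | COC1=CCC=C(OC)C1C | intermediate
6 | (2,6-dimethoxy-1-methylcyclohexa-2,5-dien-1-yl)lithium (dienyllithium, not isolated) | [Li]C1(C)C(OC)=CCC=C1OC | intermediate
7 | 6-{[(2S)-3,3-dimethyloxiran-2-yl]methyl}-1,5-dimethoxy-6-methylcyclohexa-1,4-diene | COC1=CCC=C(OC)C1(C)C[C@@H]2OC2(C)C | intermediate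
8 | oxocarbenium triflate: (7S)-4-methoxy-5,8,8-trimethyl-7-exo-(trimethylsilyloxy)bicyclo[3.3.1]non-3-en-9-ylidene(methyl)oxonium trifluoromethanesulfonate (not isolated; core as in 20) | C[Si](C)(C)O[C@H]1C[C@@]2(C)C(=[O+]C)[C@H](CC=C2OC)C1(C)C.[O-]S(=O)(=O)C(F)(F)F | intermediate
9 | (7S)-4,9-dimethoxy-5,8,8-trimethyl-7,9-epoxybicyclo[3.3.1]non-3-ene (oxygen bridge from exo C7 to C9; bridgeheads as in 20) | O3[C@H]1C[C@@]2(C)[C@]3(OC)[C@H](CC=C2OC)C1(C)C | intermediate
10 | (7S)-4,9-dimethoxy-5,8,8-trimethyl-7,9-epoxybicyclo[3.3.1]non-3-en-2-one (bridgeheads as in 20) | O3[C@H]1C[C@@]2(C)[C@]3(OC)[C@H](C(=O)C=C2OC)C1(C)C | intermediate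
11 | (7S)-7-hydroxy-4-methoxy-5,8,8-trimethylbicyclo[3.3.1]non-3-ene-2,9-dione (hydroxyl exo; bridgeheads as in 20) | O[C@H]1C[C@@]2(C)C(=O)[C@H](C(=O)C=C2OC)C1(C)C | intermediate
12 | 4-methoxy-5,8,8-trimethylbicyclo[3.3.1]non-3-ene-2,7,9-trione (bridgeheads as in 20) | O=C1C[C@@]2(C)C(=O)[C@H](C(=O)C=C2OC)C1(C)C | intermediate
13 | 4-methoxy-5,8,8-trimethyl-7-methylidenebicyclo[3.3.1]non-3-ene-2,9-dione (bridgeheads as in 20) | C=C1C[C@@]2(C)C(=O)[C@H](C(=O)C=C2OC)C1(C)C | intermediate
14 | C1-lithio derivative of 13 (bridgehead organolithium, not isolated) | C=C1C[C@@]2(C)C(=O)[C@]([Li])(C(=O)C=C2OC)C1(C)C | intermediate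
15 | 4-methoxy-5,8,8-trimethyl-7-methylidene-1-(3-methylbut-2-en-1-yl)bicyclo[3.3.1]non-3-ene-2,9-dione (bridgeheads as in 20) | C=C1C[C@@]2(C)C(=O)[C@](CC=C(C)C)(C(=O)C=C2OC)C1(C)C | intermediate
16 | 7-endo-[(9-borabicyclo[3.3.1]nonan-9-yl)methyl]-4-methoxy-5,8,8-trimethyl-1-(3-methylbut-2-en-1-yl)bicyclo[3.3.1]non-3-ene-2,9-dione (B-alkyl-9-BBN, not isolated) | B1(C2CCCC1CCC2)C[C@@H]1C[C@@]2(C)C(=O)[C@](CC=C(C)C)(C(=O)C=C2OC)C1(C)C | intermediate
17 | (7R)-4-methoxy-5,8,8-trimethyl-1,7-bis(3-methylbut-2-en-1-yl)bicyclo[3.3.1]non-3-ene-2,9-dione (C7 group endo; bridgeheads as in 20) | CC(C)=CC[C@@H]1C[C@@]2(C)C(=O)[C@](CC=C(C)C)(C(=O)C=C2OC)C1(C)C | intermediate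
18 | C3-lithio derivative of 17 (vinyllithium, not isolated) | CC(C)=CC[C@@H]1C[C@@]2(C)C(=O)[C@](CC=C(C)C)(C(=O)C([Li])=C2OC)C1(C)C | intermediate
19 | (7R)-4-methoxy-5,8,8-trimethyl-1,7-bis(3-methylbut-2-en-1-yl)-3-(2-methylpropanoyl)bicyclo[3.3.1]non-3-ene-2,9-dione (methyl enol ether of 20) | CC(C)=CC[C@@H]1C[C@@]2(C)C(=O)[C@](CC=C(C)C)(C(=O)C(C(=O)C(C)C)=C2OC)C1(C)C | intermediate
20 | (1R,5R,7R)-4-hydroxy-5,8,8-trimethyl-1,7-bis(3-methylbut-2-en-1-yl)-3-(2-methylpropanoyl)bicyclo[3.3.1]non-3-ene-2,9-dione (CNP0265287.1) | CC(C)=CC[C@@H]1C[C@@]2(C)C(=O)[C@](CC=C(C)C)(C(=O)C(C(=O)C(C)C)=C2O)C1(C)C | target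

## Step count and least certain steps

Total step count: 13. Longest linear sequence: 12 steps (1 to 20 through steps 1, 2 and 4–13); from 4 it is 11 steps.

**Step 5 (key step).** Three processes are most likely to go wrong:
- hydride shift or elimination of the silylated epoxide instead of C–C bond formation;
- acid-triggered hydrolysis or oligomerization of the very labile bis(enol ether);
- incomplete discrimination between the two enol ethers. This last one lowers the yield, not the enantiomeric purity, as long as the diastereomer is removed.

Fallback: it sets out from 7 and changes the nucleophile and the order of events. The doubly allylic CH2 of 7 is oxidized first (t-BuOOH, Rh2(caprolactamate)4, K2CO3, CH2Cl2) to the cross-conjugated dienone (S)-4-[(3,3-dimethyloxiran-2-yl)methyl]-3,5-dimethoxy-4-methylcyclohexa-2,5-dien-1-one F1. This vinylogous ester is not acid-labile, so the epoxide can be opened with BF3·OEt2 or EtAlCl2 at higher temperature. The α-carbon of one vinylogous ester then takes the role of C1, and the same ketal closure gives 10 directly. The route is rejoined at 10, and step 6 is no longer needed.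

**Step 6.** The likely failures are attack of the oxidant at the electron-rich enol ether double bond, trapping of the allyl radical at C4 instead of C2 (which would lead to the transposed enone), and over-oxidation.

Fallback: it sets out from 9 and replaces C–H oxidation by alkene oxidation.
- The enol ether is dehydrogenated with Pd(OAc)2 in aqueous MeCN to the transposed enone (7S)-9-methoxy-5,8,8-trimethyl-7,9-epoxybicyclo[3.3.1]non-2-en-4-one F2.
- Wacker–Tsuji oxidation of F2 (Na2PdCl4, t-BuOOH, aqueous AcOH) puts oxygen on the β-carbon C2 and hydrolyses the ketal in the same flask. It gives the β-diketone (7S)-7-hydroxy-5,8,8-trimethylbicyclo[3.3.1]nonane-2,4,9-trione F3.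
- O-Methylation with Me3SiCHN2 and separation of the two enol ether regioisomers give the C4-methoxy isomer, which is 11.

The route is rejoined at 11, and step 7 is no longer needed.

**Step 9.** The likely failures are insufficient discrimination between the C7 and C9 ketones while C1 still carries hydrogen, enolization of C7 toward C6 that stalls the olefination, and base-induced retro-Claisen opening at C1.

Fallback: it sets out from 11 and changes the order, so that C9 is flanked by two quaternary carbons before any olefination.
- Silylation (Et3SiCl, imidazole) gives the triethylsilyl ether F4.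
- Bridgehead prenylation (LiN(iPr)2, then prenyl bromide) gives the C1-prenylated silyl ether F5.
- Desilylation (HF·pyridine) gives the C1-prenylated alcohol F6.
- Dess–Martin oxidation gives the C1-prenylated 7-ketone F7.
- Methylenation of F7 (Ph3P=CH2, or the Zn/CH2Br2/TiCl4 reagent) gives 15.

The route is rejoined at 15, and step 10 is no longer needed.

**Step 11.** The likely failures are slow hydroboration next to the quaternary C8, which would let the borane reach the prenyl alkene or the C9 ketone, and slow transmetalation of the β-branched alkylborane with competing β-hydride elimination or protodeboronation.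

Fallback: it sets out from 15 and replaces the palladium cross-coupling by an SN2 alkylation of a cuprate.
- Iridium-catalysed hydroboration with pinacolborane ([Ir(cod)Cl]2, dppe; ketones and trisubstituted alkenes are not touched; same exo-face addition) and oxidation with NaBO3 give the endo hydroxymethyl compound F8.
- I2, PPh3 and imidazole convert it into the endo iodomethyl compound F9.
- F9 is coupled with lithium bis(2-methylprop-1-enyl)cuprate, (Me2C=CH)2CuLi, in Et2O–THF at −40 to 0 °C to give 17.

The route is rejoined at 17.

## Further compounds

F1 | step 5 | (S)-4-[(3,3-dimethyloxiran-2-yl)methyl]-3,5-dimethoxy-4-methylcyclohexa-2,5-dien-1-one | COC1=CC(=O)C=C(OC)C1(C)C[C@@H]2OC2(C)C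
F2 | step 6 | (7S)-9-methoxy-5,8,8-trimethyl-7,9-epoxybicyclo[3.3.1]non-2-en-4-one | O3[C@H]1C[C@@]2(C)[C@]3(OC)[C@H](C=CC2=O)C1(C)C
F3 | step 6 | (7S)-7-hydroxy-5,8,8-trimethylbicyclo[3.3.1]nonane-2,4,9-trione (hydroxyl exo) | O[C@H]1C[C@@]2(C)C(=O)[C@H](C(=O)CC2=O)C1(C)C
F4 | step 9 | (7S)-4-methoxy-5,8,8-trimethyl-7-(triethylsilyloxy)bicyclo[3.3.1]non-3-ene-2,9-dione | CC[Si](CC)(CC)O[C@H]1C[C@@]2(C)C(=O)[C@H](C(=O)C=C2OC)C1(C)C
F5 | step 9 | (7S)-4-methoxy-5,8,8-trimethyl-1-(3-methylbut-2-en-1-yl)-7-(triethylsilyloxy)bicyclo[3.3.1]non-3-ene-2,9-dione | CC[Si](CC)(CC)O[C@H]1C[C@@]2(C)C(=O)[C@](CC=C(C)C)(C(=O)C=C2OC)C1(C)C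
F6 | step 9 | (7S)-7-hydroxy-4-methoxy-5,8,8-trimethyl-1-(3-methylbut-2-en-1-yl)bicyclo[3.3.1]non-3-ene-2,9-dione | O[C@H]1C[C@@]2(C)C(=O)[C@](CC=C(C)C)(C(=O)C=C2OC)C1(C)C
F7 | step 9 | 4-methoxy-5,8,8-trimethyl-1-(3-methylbut-2-en-1-yl)bicyclo[3.3.1]non-3-ene-2,7,9-trione | O=C1C[C@@]2(C)C(=O)[C@](CC=C(C)C)(C(=O)C=C2OC)C1(C)C
F8 | step 11 | 7-endo-(hydroxymethyl)-4-methoxy-5,8,8-trimethyl-1-(3-methylbut-2-en-1-yl)bicyclo[3.3.1]non-3-ene-2,9-dione | OC[C@@H]1C[C@@]2(C)C(=O)[C@](CC=C(C)C)(C(=O)C=C2OC)C1(C)C
F9 | step 11 | 7-endo-(iodomethyl)-4-methoxy-5,8,8-trimethyl-1-(3-methylbut-2-en-1-yl)bicyclo[3.3.1]non-3-ene-2,9-dione | IC[C@@H]1C[C@@]2(C)C(=O)[C@](CC=C(C)C)(C(=O)C=C2OC)C1(C)C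
A1 | alternative 1 | (4R)-1-methoxy-2,5,5-trimethyl-4,6-bis(3-methylbut-2-en-1-yl)cyclohex-1-ene | COC1=C(C)C[C@@H](CC=C(C)C)C(C)(C)C1CC=C(C)C
A2 | alternative 1 | malonyl dichloride | O=C(Cl)CC(Cl)=O
A3 | alternative 1 | (7R)-5,8,8-trimethyl-1,7-bis(3-methylbut-2-en-1-yl)bicyclo[3.3.1]nonane-2,4,9-trione with the C7 group exo | CC(C)=CC[C@@H]1C[C@]2(C)C(=O)[C@@](CC=C(C)C)(C(=O)CC2=O)C1(C)C
A4 | alternative 2 | 2-methyl-1-[2,4,6-trihydroxy-3-methyl-5-(3-methylbut-2-en-1-yl)phenyl]propan-1-one | CC(C)C(=O)c1c(O)c(C)c(O)c(CC=C(C)C)c1O
A5 | alternative 2 | 2-(acetoxymethyl)-3-methylbut-2-enal | CC(C)=C(COC(C)=O)C=O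
A6 | alternative 2 | 7-exo-formyl-4-hydroxy-5,8,8-trimethyl-1-(3-methylbut-2-en-1-yl)-3-(2-methylpropanoyl)bicyclo[3.3.1]non-3-ene-2,9-dione | O=C[C@H]1C[C@@]2(C)C(=O)[C@](CC=C(C)C)(C(=O)C(C(=O)C(C)C)=C2O)C1(C)C
A7 | alternative 3 | (S)-1-bromo-5-methyl-2-(prop-1-en-2-yl)hex-4-ene (lavandulyl bromide) | BrC[C@@H](CC=C(C)C)C(C)=C
A8 | alternative 3 | 1,5-dimethoxy-6-methyl-6-[(2R)-5-methyl-2-(prop-1-en-2-yl)hex-4-en-1-yl]cyclohexa-1,4-diene | COC1=CCC=C(OC)C1(C)C[C@@H](CC=C(C)C)C(C)=C
A9 | alternative 3 | (7R)-4-methoxy-5,8,8-trimethyl-7-exo-(3-methylbut-2-en-1-yl)bicyclo[3.3.1]non-3-en-9-one | CC(C)=CC[C@@H]1C[C@]2(C)C(=O)[C@@H](CC=C2OC)C1(C)C
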